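**Retrosynthetic overview**
1. Target 29 ⇐ seco acid 28: the 19,20-δ-lactone closes last from a cis-1,3-diaxial C4–CO2H / C10–CH2OH pair; the acid is unmasked from an axial C4 ethynyl group by ozonolysis.
2. Spiro ether (ring C, C9–O–C13) ⇐ 8(9)-ene 25 with its C13 tertiary alcohol: β-face seleniranium ion, anti 5-exo O-capture at C9, then H-atom delivery to C8.
3. Rings A and B in one step ⇐ acyclic triene 23: a C4 propargylic cation adds to the C5=C10 olefin, which adds to C8=C9; the cis olefin geometry gives the cis-fused decalin and the 6R carbinol relays absolute configuration.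
4. 23 ⇐ Wittig union at C5=C10 of α-formyl ylide 18 (C1–C4, C10, C18–C20) with aldehyde 12, whose C6 oxygen comes from a proline α-aminoxylation.
5. 12 ⇐ D-malic acid (C13–C16, γ-lactone) + homoallylic iodide 5 (from cyclopropyl methyl ketone). Ring order: γ-lactone, then A+B together, then the spiro ether, then the δ-lactone.

Assumption: the SMILES is read literally as 4S,5S,6R,8R,9R,10S,13R, i.e. H-5 is syn to C20 (cis-fused decalin, 5β-H).
Locants: labdane numbering (C19 = δ-lactone C=O on C4; C20 = OCH2 on C10; C16 = γ-lactone C=O; C17 = methyl on C8); β is the face of C20. Compounds 15–23 are 1:1 mixtures at C4 (this centre is ionised in step 12); a minor 8Z isomer from step 2 converges in step 12.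

**Step 1**
Reactants: 1 cyclopropyl methyl ketone; 2 2-(2-bromoethyl)-1,3-dioxolane
Product: 4 2-cyclopropyl-4-(1,3-dioxolan-2-yl)butan-2-ol (racemic), via [2-(1,3-dioxolan-2-yl)ethyl]magnesium bromide 3 (not isolated)
Conditions: Mg, THF, 25 °C; then 1, 0 °C; aq NH4Cl
Reagents that add atoms: none
Why: Grignard addition joins the acetal-protected C5–C7 unit to the ketone carbon (future C8 with its C17 methyl); the racemic carbinol centre is destroyed in step 2.

**Step 2**
Reactants: 4 2-cyclopropyl-4-(1,3-dioxolan-2-yl)butan-2-ol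
Product: 5 2-[(3E)-6-iodo-3-methylhex-3-en-1-yl]-1,3-dioxolane
Conditions: MgI2, Et2O, reflux
Reagents that add atoms: magnesium iodide, [Mg+2].[I-].[I-]
Why: Julia cyclopropylcarbinyl-to-homoallyl rearrangement; iodide opens the ring of the magnesium-activated tertiary carbinol, and the E trisubstituted olefin (C8=C9) predominates because the longer chain avoids the departing ring carbon.

**Step 3**
Reactants: 6 (R)-malic acid
Product: 7 2-[(2R,4R)-2-tert-butyl-5-oxo-1,3-dioxolan-4-yl]acetic acid
Conditions: t-BuCHO, TsOH (cat.), H2SO4 (cat.), pentane, reflux (Dean–Stark); recrystallise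
Reagents that add atoms: pivalaldehyde, CC(C)(C)C=O
Why: Seebach acetalisation of the α-hydroxy acid; the thermodynamically preferred cis acetal places tert-butyl cis to the CH2CO2H group, which fixes the new acetal centre as R.

**Step 4**
Reactants: 7 2-[(2R,4R)-2-tert-butyl-5-oxo-1,3-dioxolan-4-yl]acetic acid; 5 2-[(3E)-6-iodo-3-methylhex-3-en-1-yl]-1,3-dioxolane
Product: 9 2-[(2R,4R)-2-tert-butyl-4-[(3E)-6-(1,3-dioxolan-2-yl)-4-methylhex-3-en-1-yl]-5-oxo-1,3-dioxolan-4-yl]acetic acid, via dilithium enolate 8 (not isolated)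
Conditions: LiN(iPr)2 (2.1 equiv), THF/DMPU, −78 °C; then 5, −78 to −20 °C; cold 1 M HCl
Reagents that add atoms: none
Why: Seebach self-regeneration of stereocentres; the enolate is alkylated on the face anti to tert-butyl, so the C12 chain replaces H with retention and the quaternary C13 centre is set as R.

**Step 5**
Reactants: 9 alkylated dioxolanone acid
Product: 12 (4E)-7-[(3R)-3-hydroxy-2-oxooxolan-3-yl]-4-methylhept-4-enal, via acyl imidazolide 10 (not isolated), via hydroxyethyl dioxolanone 11 (not isolated)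
Conditions: 1,1'-carbonyldiimidazole, THF, 25 °C; NaBH4, THF/H2O, 0 °C; then 2 M HCl, THF, 25 °C
Reagents that add atoms: water, O
Why: Chemoselective borohydride reduction of the activated carboxyl (the olefin is untouched), then acid-catalysed translactonisation in which the new primary alcohol attacks the dioxolanone carbonyl and expels pivalaldehyde; C13 is not involved, and the dioxolane is hydrolysed to the C5 aldehyde in the same pot.

**Step 6**
Reactants: 13 6-chlorohexan-2-one
Product: 15 (7-chloro-3-methoxy-3-methylhept-1-yn-1-yl)trimethylsilane (racemic), via lithium alkoxide 14 (not isolated)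
Conditions: Me3SiC≡CH, n-BuLi, THF, −78 °C; then 13; then MeI, DMPU, −78 to 0 °C
Reagents that add atoms: (trimethylsilyl)acetylene, C#C[Si](C)(C)C; iodomethane, CI
Why: Acetylide 1,2-addition followed by Williamson O-methylation gives the tertiary propargylic methyl ether (future C4 with C18 methyl and the C19 alkyne carbon); its racemic centre is ionised in step 12.

**Step 7**
Reactants: 15 (7-chloro-3-methoxy-3-methylhept-1-yn-1-yl)trimethylsilane
Product: 16 [5-methoxy-5-methyl-7-(trimethylsilyl)hept-6-yn-1-yl]triphenylphosphonium iodide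
Conditions: NaI, PPh3, MeCN, reflux
Reagents that add atoms: triphenylphosphine, c1ccc(cc1)P(c1ccccc1)c1ccccc1; sodium iodide, [Na+].[I-]
Why: Finkelstein exchange then SN2 quaternisation of the primary halide; the tertiary ether and silylalkyne are inert.

**Step 8**
Reactants: 16 phosphonium iodide
Product: 18 6-methoxy-6-methyl-2-(triphenyl-λ5-phosphanylidene)-8-(trimethylsilyl)oct-7-ynal, via non-stabilised ylide 17 (not isolated)
Conditions: KN(SiMe3)2 (2.1 equiv), THF, −78 °C; HCO2Et, −78 to 25 °C
Reagents that add atoms: ethyl formate, CCOC=O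
Why: Bestmann-type C-formylation of the ylide followed by a second deprotonation gives the stabilised α-formyl ylide; the formyl carbon becomes C20.

**Step 9**
Reactants: 12 (4E)-7-[(3R)-3-hydroxy-2-oxooxolan-3-yl]-4-methylhept-4-enal; 18 α-formyl ylide
Product: 20 acyclic E-enal (C20 = CHO on C10; C5=C10 E; 6R ONHPh; 8E; 13R hydroxy lactone), via α-anilinooxy aldehyde 19 (not isolated)
Conditions: L-proline (20 mol %), PhN=O (0.95 equiv), CHCl3, 0 °C; then 18, CH2Cl2, 0 to 35 °C
Reagents that add atoms: nitrosobenzene, O=Nc1ccccc1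
Why: Proline enamine α-aminoxylation (L-proline gives the 6R centre), then Wittig olefination with the stabilised ylide, which gives the E enal (CHO trans to C6), i.e. the C5=C10 olefin with C6 cis to C1 that step 12 needs.

**Step 10**
Reactants: 20 acyclic E-enal
Product: 22 acyclic triol (C20 CH2OH; 6R OH; 13R OH), via anilinooxy allylic alcohol 21 (not isolated)
Conditions: NaBH4, CeCl3·7H2O, MeOH, −40 °C; then Zn, AcOH, 25 °C
Reagents that add atoms: none
Why: Luche 1,2-reduction touches only the enal (the lactone survives), and zinc in acetic acid cleaves the N–O bond reductively; no stereocentre or olefin geometry changes.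

**Step 11**
Reactants: 22 acyclic triol
Product: 23 acyclic tris(tert-butyldimethylsilyl) ether
Conditions: t-BuMe2SiOTf, 2,6-lutidine, CH2Cl2, −78 to 0 °C
Reagents that add atoms: tert-butyldimethylsilyl trifluoromethanesulfonate, CC(C)(C)[Si](C)(C)OS(=O)(=O)C(F)(F)F
Why: The silyl triflate silylates the primary, secondary and tertiary (α-hydroxy lactone) hydroxyls, so no free OH can capture the cationic intermediates of step 12.

**Step 12**
Reactants: 23 acyclic tris(tert-butyldimethylsilyl) ether
Product: 24 cis-fused bicyclic 8(9)-ene (5β-H; 10β-CH2OSi; 4β-C≡C–SiMe3 and 4α-CH3; 6β-OSi)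
Conditions: Me3SiOTf (0.3 equiv), CH2Cl2/(CF3)2CHOH 10:1, −78 to 0 °C
Reagents that add atoms: none
Why: Proposed new method: Me3SiOTf ionises the tertiary propargylic methyl ether (any enyne from proton loss is re-protonated by the TfOH formed) to a C4 cation that adds to C5 while C9 adds to C10 in a concerted anti chair–chair Stork–Eschenmoser bicyclisation, so the cis C5=C10 geometry gives the cis ring fusion (H-5 syn to C20), A(1,3) strain at the 6R silyloxy centre puts C7 on the face of C10 that C9 attacks and so fixes C5 and C10 with the 6-oxygen equatorial, the slim alkynyl group (A value about 0.4 against 1.7 for methyl) takes the axial site at C4 cis to C20, and the C8 cation loses H-9 to the thermodynamic tetrasubstituted olefin under the acidic conditions; closest known reaction types are Johnson allylic-cation-initiated cation–olefin polycyclisation and Lewis-acid propargylic substitution.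

**Step 13**
Reactants: 24 cis-fused bicyclic 8(9)-ene
Product: 25 bicyclic ene-triol with terminal alkyne
Conditions: Bu4NF, AcOH, THF, 25 to 40 °C
Reagents that add atoms: none
Why: Fluoride-mediated desilylation cleaves the three Si–O bonds and the alkynyl C–Si bond; the acetic acid buffer protects the lactone, and no stereocentre is touched.

**Step 14**
Reactants: 25 bicyclic ene-triol
Product: 26 8β-phenylselanyl 9α,13-spiro ether
Conditions: PhSeCl, K2CO3, CH2Cl2, −78 °C
Reagents that add atoms: benzeneselenenyl chloride, Cl[Se]c1ccccc1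
Why: Phenylseleno-etherification; the seleniranium ion forms on the β face of the 8(9)-ene (the α face at C8 is shielded by the axial C1 methylene of the cis-fused ring A) and is opened anti by the C13 hydroxyl in a 5-exo mode at C9 (6-endo attack at C8 would need the blocked α face), which sets the 9α-O/11β spiro centre (9S) and leaves the C17 methyl α.

**Step 15**
Reactants: 26 8β-phenylselanyl spiro ether
Product: 27 spiro ether alkyne diol (8α-methyl, 8β-H)
Conditions: Bu3SnH, AIBN (cat.), PhMe, 80 °C
Reagents that add atoms: none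
Why: Radical chain deselenation; the planar tertiary C8 radical takes hydrogen from Bu3SnH on the open β face (the α face is blocked by the syn-axial C1 methylene), which gives the 8R centre with the methyl α.

**Step 16**
Reactants: 27 spiro ether alkyne diol
Product: 29 target CNP0393616.2, via seco acid 28 (not isolated)
Conditions: O3, CH2Cl2, −78 to −20 °C; then H2O, 25 °C; camphorsulfonic acid (cat.)
Reagents that add atoms: ozone, [O-][O+]=O
Why: Ozonolysis cleaves the terminal alkyne to the C19 carboxylic acid (the terminal carbon leaves as formic acid), and the axial C4 acid and axial C10 CH2OH (cis-1,3-diaxial) lactonise to the δ-lactone; C6 is anti to C19 and its OH cannot compete, and no stereocentre changes.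

**Compound list**
1 | cyclopropyl methyl ketone | CC(=O)C1CC1 | starting material
2 | 2-(2-bromoethyl)-1,3-dioxolane | BrCCC1OCCO1 | starting material
3 | [2-(1,3-dioxolan-2-yl)ethyl]magnesium bromide | Br[Mg]CCC1OCCO1 | intermediate (not isolated)
4 | 2-cyclopropyl-4-(1,3-dioxolan-2-yl)butan-2-ol (racemic) | CC(O)(CCC1OCCO1)C1CC1 | intermediate
5 | 2-[(3E)-6-iodo-3-methylhex-3-en-1-yl]-1,3-dioxolane | ICC/C=C(\C)CCC1OCCO1 | intermediate
6 | (R)-malic acid (D-malic acid) | O[C@H](CC(=O)O)C(=O)O | starting material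
7 | 2-[(2R,4R)-2-tert-butyl-5-oxo-1,3-dioxolan-4-yl]acetic acid (cis acetal) | CC(C)(C)[C@@H]1O[C@H](CC(=O)O)C(=O)O1 | intermediate
8 | dilithium enolate-carboxylate of 7 (acetal centre R) | [Li+].[Li+].CC(C)(C)[C@@H]1OC(CC(=O)[O-])=C([O-])O1 | intermediate (not isolated)
9 | 2-[(2R,4R)-2-tert-butyl-4-[(3E)-6-(1,3-dioxolan-2-yl)-4-methylhex-3-en-1-yl]-5-oxo-1,3-dioxolan-4-yl]acetic acid | CC(C)(C)[C@@H]1O[C@@](CC(=O)O)(CC/C=C(\C)CCC2OCCO2)C(=O)O1 | intermediate
10 | acyl imidazolide of 9 | CC(C)(C)[C@@H]1O[C@@](CC(=O)n2ccnc2)(CC/C=C(\C)CCC2OCCO2)C(=O)O1 | intermediate (not isolated)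
11 | (2R,5R)-2-tert-butyl-5-[(3E)-6-(1,3-dioxolan-2-yl)-4-methylhex-3-en-1-yl]-5-(2-hydroxyethyl)-1,3-dioxolan-4-one | CC(C)(C)[C@@H]1O[C@@](CCO)(CC/C=C(\C)CCC2OCCO2)C(=O)O1 | intermediate (not isolated)
12 | (4E)-7-[(3R)-3-hydroxy-2-oxooxolan-3-yl]-4-methylhept-4-enal | O=CCC/C(C)=C/CC[C@@]1(O)CCOC1=O | intermediate
13 | 6-chlorohexan-2-one | CC(=O)CCCCCl | starting material
14 | lithium 7-chloro-3-methyl-1-(trimethylsilyl)hept-1-yn-3-olate (racemic) | [Li+].CC([O-])(CCCCCl)C#C[Si](C)(C)C | intermediate (not isolated)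
15 | (7-chloro-3-methoxy-3-methylhept-1-yn-1-yl)trimethylsilane (racemic) | CC(OC)(CCCCCl)C#C[Si](C)(C)C | intermediate
16 | [5-methoxy-5-methyl-7-(trimethylsilyl)hept-6-yn-1-yl]triphenylphosphonium iodide (racemic) | CC(OC)(CCCC[P+](c1ccccc1)(c1ccccc1)c1ccccc1)C#C[Si](C)(C)C.[I-] | intermediate
17 | [5-methoxy-5-methyl-7-(trimethylsilyl)hept-6-yn-1-ylidene]triphenyl-λ5-phosphane (racemic) | CC(OC)(CCCC=P(c1ccccc1)(c1ccccc1)c1ccccc1)C#C[Si](C)(C)C | intermediate (not isolated)
18 | 6-methoxy-6-methyl-2-(triphenyl-λ5-phosphanylidene)-8-(trimethylsilyl)oct-7-ynal (racemic) | CC(OC)(CCCC(C=O)=P(c1ccccc1)(c1ccccc1)c1ccccc1)C#C[Si](C)(C)C | intermediate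
19 | (2R,4E)-7-[(3R)-3-hydroxy-2-oxooxolan-3-yl]-4-methyl-2-[(phenylamino)oxy]hept-4-enal | O=C[C@H](ONc1ccccc1)C/C(C)=C/CC[C@@]1(O)CCOC1=O | intermediate (not isolated)
20 | acyclic enal: C20 = CHO on C10; C5=C10 E (CHO trans to C6, C6 cis to C1); 6R ONHPh; C8=C9 E; 13R 3-hydroxy-2-oxooxolan-3-yl; C4 bears OMe, CH3 and C≡C–SiMe3 (both C4 epimers) | C[Si](C)(C)C#CC(C)(OC)CCC/C(C=O)=C\[C@H](ONc1ccccc1)C/C(C)=C/CC[C@@]1(O)CCOC1=O | intermediate
21 | as 20 with C20 = CH2OH | C[Si](C)(C)C#CC(C)(OC)CCC/C(CO)=C\[C@H](ONc1ccccc1)C/C(C)=C/CC[C@@]1(O)CCOC1=O | intermediate (not isolated)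
22 | acyclic triol: C20 CH2OH; 6R OH; 13R OH; olefins as in 20 | C[Si](C)(C)C#CC(C)(OC)CCC/C(CO)=C\[C@H](O)C/C(C)=C/CC[C@@]1(O)CCOC1=O | intermediate
23 | tris(tert-butyldimethylsilyl) ether of 22 (C20-O, C6-O, C13-O) | C[Si](C)(C)C#CC(C)(OC)CCC/C(CO[Si](C)(C)C(C)(C)C)=C\[C@H](O[Si](C)(C)C(C)(C)C)C/C(C)=C/CC[C@@]1(O[Si](C)(C)C(C)(C)C)CCOC1=O | intermediate
24 | cis-fused bicyclic 8(9)-ene: 5β-H; 10β-CH2OSi; 4β-C≡C–SiMe3, 4α-CH3; 6β-OSi; C9 bears CH2CH2-[(3R)-3-silyloxy-2-oxooxolan-3-yl] (Si = t-BuMe2Si) | CC1=C(CC[C@@]2(O[Si](C)(C)C(C)(C)C)CCOC2=O)[C@@]3(CO[Si](C)(C)C(C)(C)C)CCC[C@](C)(C#C[Si](C)(C)C)[C@H]3[C@H](O[Si](C)(C)C(C)(C)C)C1 | intermediate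
25 | desilylated 24: 6β-OH; 10β-CH2OH; 13R OH; 4β-C≡CH | CC1=C(CC[C@@]2(O)CCOC2=O)[C@@]3(CO)CCC[C@](C)(C#C)[C@H]3[C@H](O)C1 | intermediate
26 | 8β-phenylselanyl-9α,13-epoxy spiro ether (8α-CH3; C11 β; 13R spiro lactone; 6β-OH; 10β-CH2OH; 4β-C≡CH) | C[C@]1([Se]c2ccccc2)C[C@@H](O)[C@H]2[C@](CO)(CCC[C@]2(C)C#C)[C@@]12CC[C@]1(CCOC1=O)O2 | intermediate
27 | as 26 with 8β-H in place of SePh | C[C@@H]1C[C@@H](O)[C@H]2[C@](CO)(CCC[C@]2(C)C#C)[C@@]12CC[C@]1(CCOC1=O)O2 | intermediate
28 | seco acid: as 27 with 4β-CO2H in place of C≡CH | C[C@@H]1C[C@@H](O)[C@H]2[C@](CO)(CCC[C@]2(C)C(=O)O)[C@@]12CC[C@]1(CCOC1=O)O2 | intermediate (not isolated)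
29 | CNP0393616.2 (4S,5S,6R,8R,9R,10S,13R) | C[C@@H]1C[C@@H](O)[C@H]2[C@]3(CCC[C@]2(C)C(=O)OC3)[C@@]12CC[C@]1(CCOC1=O)O2 | target

**Totals**
Total step count: 16. Longest linear sequence: 12 steps (1, 2, 4, 5, 9–16).

**Steps most likely to fail**

Step 12 (bicyclisation). The risks are that the doubly allylically oxygenated C5=C10 olefin is a poor nucleophile, that the allylic silyl ethers ionise under the Lewis acid, and that the olefin isomers do not converge on the 8(9)-ene. The fallback sets out from 23 and comes back at 24. Ionising 23 in the presence of a hindered base (Me3SiOTf, 2,6-di-tert-butyl-4-methylpyridine, CH2Cl2, −78 °C) stops at elimination and gives the cross-conjugated C4 exo-methylene enyne F1 (its endocyclic isomer behaves the same way). F1 is then cyclised by hydrogen-atom transfer and radical–polar crossover (Co(salen) containing divalent cobalt, N-fluoro-2,4,6-trimethylpyridinium triflate, PhSiH3, (CF3)2CHOH, 0 °C). The cobalt hydride puts H on the CH2 terminus, and oxidation of the propargylic radical regenerates the same C4 cation with no Lewis acid present, so the silyl ethers cannot ionise; the cation follows the same concerted bicyclisation, and a trace of TsOH converges the olefin isomers to 24.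

Step 14 (spiro-etherification). The risks are 6-endo opening, reaction through an α-face seleniranium ion (giving the 9-epimer), and addition of selenium to the alkyne. The fallback sets out from 25 and comes back at 27 with no new compound. Photoredox hydroetherification (9-mesityl-10-methylacridinium tetrafluoroborate, methyl thiosalicylate as H-atom donor, blue LEDs, ClCH2CH2Cl) oxidises the tetrasubstituted olefin to its radical cation; the C13 hydroxyl adds 5-exo at C9, and the thiol delivers hydrogen to the C8 radical from the open β face. This gives 27 directly and bypasses 26.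

Step 9 (aminoxylation/Wittig). The risk is that the hindered α-formyl ylide reacts too slowly with the labile α-anilinooxy aldehyde. The fallback sets out from 15 and comes back at 20. S-Ethyl 2-(diethoxyphosphoryl)ethanethioate is alkylated with 15 (NaH, NaI, DMF) to give the thioester phosphonate F2. A Horner–Wadsworth–Emmons reaction of F2 with the aldehyde 19 generated in situ (LiCl, i-Pr2NEt, MeCN, 0 °C) gives the E α,β-unsaturated thioester F3. Fukuyama reduction of F3 (Et3SiH, Pd/C, acetone) then gives the enal 20.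

**Further compounds**
F1 | step 12 | C4 exo-methylene enyne from 23 by loss of methanol (tris-silyl ether; olefins and stereocentres as in 23) | C=C(CCC/C(CO[Si](C)(C)C(C)(C)C)=C\[C@H](O[Si](C)(C)C(C)(C)C)C/C(C)=C/CC[C@@]1(O[Si](C)(C)C(C)(C)C)CCOC1=O)C#C[Si](C)(C)C
F0 | step 14 | none | none
F2 | step 9 | S-ethyl 2-(diethoxyphosphoryl)-6-methoxy-6-methyl-8-(trimethylsilyl)oct-7-ynethioate (racemic centres) | CCOP(=O)(OCC)C(CCCC(C)(OC)C#C[Si](C)(C)C)C(=O)SCC
F3 | step 9 | S-ethyl thioester analogue of 20 (C20 = C(=O)SEt; C5=C10 E; 6R ONHPh; 13R) | C[Si](C)(C)C#CC(C)(OC)CCC/C(C(=O)SCC)=C\[C@H](ONc1ccccc1)C/C(C)=C/CC[C@@]1(O)CCOC1=O
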